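The route cuts the side chain at its doubly allylic methylene. This is the bond between C5' (CH2) and vinylic C6' inside the skipped diene C3'=C4'–C5'–C6'=C7', which hangs on the quaternary ring carbon C3 of the cyclohexane. In one operation, hydrozirconation of a citronellal-derived alkyne and palladium-catalysed coupling with allylic transposition should form this bond, set both E alkenes and erase a stereorandom C–Cl centre. The precursor is a secondary isopropenyl-substituted chloride, made by ene-type chlorination of a homoprenyl group. The ring grows from one catalytically set stereocentre (C4), which is relayed to C3 and C2. A temporary vinyl δ-lactone locks the Z tetrasubstituted alkene.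

Key step: step 10

Labels: ring carbons are C1–C6 (C1 = ketone, later alkylidene carbon; C2 = CH bearing the three-carbon arm C1''–C3''; C3 = quaternary carbon; C4 = CH–CH3). The chain on C3 is C1'–C13', counted from the ring.
Assumption: C1'' in 11, 13 and 14 and the C–Cl carbon in 17 are carried as epimer mixtures, because both centres are removed later.

Step 1
Reactants: 1 propanal; 2 but-3-en-2-one
Product: 3 (R)-2-methyl-5-oxohexanal
Conditions: (S)-2-[methoxy(diphenyl)methyl]pyrrolidine (5 mol %), ethyl 3,4-dihydroxybenzoate (20 mol %), neat, 4 °C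
Reagents that add atoms: none
Why: Enamine-catalysed asymmetric Michael addition, in which the diphenyl(methoxy)methyl group of the (S)-pyrrolidine shields one face of the E-enamine of 1 so that 2 should add from the open face and set the methyl-bearing centre (the later ring carbon C4) as R.

Step 2
Reactants: 3 (R)-2-methyl-5-oxohexanal
Product: 4 (R)-4-methylcyclohex-2-en-1-one
Conditions: LiOH (0.1 equiv), i-PrOH, rt
Reagents that add atoms: none
Why: Intramolecular aldol condensation (the ring-closing half of a Robinson annulation), in which the methyl ketone enolate attacks the aldehyde in a 6-(enolexo)-exo-trig closure and water is lost, while the mild catalytic base should leave the γ-stereocentre C4 untouched.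

Step 3
Reactants: 4 (R)-4-methylcyclohex-2-en-1-one; 5 5-bromo-2-methylpent-2-ene
Product: 8 (R)-4-methyl-3-(4-methylpent-3-en-1-yl)cyclohex-2-en-1-one, via homoprenylmagnesium bromide 6 (not isolated), via bromomagnesium enolate 7 (not isolated)
Conditions: 5, Mg, THF, reflux; CuBr·SMe2 (10 mol %), 4, THF, −78 to −40 °C; then PhS(Cl)=N-t-Bu, −78 °C to rt
Reagents that add atoms: none
Why: Copper-catalysed conjugate addition of 6 gives the regiodefined enolate 7, which the sulfinimidoyl chloride should dehydrogenate through α-sulfenimidation and syn elimination (Mukaiyama dehydrogenation, overall a one-pot β-alkylation of an enone), so the transient C3 centre vanishes again and C4 is not involved.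

Step 4
Reactants: 8 (R)-4-methyl-3-(4-methylpent-3-en-1-yl)cyclohex-2-en-1-one; 9 acrolein
Product: 11 (2R,3R,4R)-2-(1-hydroxyprop-2-en-1-yl)-3,4-dimethyl-3-(4-methylpent-3-en-1-yl)cyclohexan-1-one (epimers at C1''), via lithium enolate 10 (not isolated)
Conditions: Me2CuLi (from MeLi and CuI), Et2O, −20 to 0 °C; then 9, THF, −78 °C; aq NH4Cl
Reagents that add atoms: Me2CuLi (lithium dimethylcuprate), [Li+].C[Cu-]C
Why: Tandem cuprate conjugate addition–aldol reaction, in which allylic 1,2-strain with the C3 chain holds the C4 methyl group pseudoaxial so that the new methyl group should enter C3 anti to it, and enolate 10 (C4 methyl equatorial, homoprenyl chain axial) should take up acrolein by axial attack on the face anti to that chain, which places the arm at C2 cis to the C3 methyl group, the carbinol centre C1'' being formed without control and removed in step 7.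

Step 5
Reactants: 11 aldol adduct; 12 2-(diethoxyphosphoryl)propanoic acid
Product: 13 2-(diethoxyphosphoryl)propanoate ester of 11
Conditions: DCC, DMAP (10 mol %), CH2Cl2, 0 °C to rt
Reagents that add atoms: none
Why: Steglich esterification of the secondary allylic alcohol under nearly neutral conditions, which should leave the epimerisable C2 centre and the β-oxygenated ketone array intact and creates no stereocentre that persists.

Step 6
Reactants: 13 2-(diethoxyphosphoryl)propanoate ester of 11
Product: 14 (7R,8R,8aS)-1-ethenyl-4,7,8-trimethyl-8-(4-methylpent-3-en-1-yl)-1,5,6,7,8,8a-hexahydro-3H-isochromen-3-one (epimers at C1'')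
Conditions: LiCl, DBU, MeCN, 0 °C to rt
Reagents that add atoms: none
Why: Intramolecular Horner–Wadsworth–Emmons olefination under Masamune–Roush conditions, in which closure of the six-membered lactone forces the new tetrasubstituted alkene C1=C to carry its carbonyl carbon cis to C2 and its methyl group cis to C6, a geometry that an intermolecular olefination could not be expected to give, and no stereocentre is formed.

Step 7
Reactants: 14 vinyl δ-lactone
Product: 16 methyl (Z)-2-[(2S,3R,4R)-3,4-dimethyl-3-(4-methylpent-3-en-1-yl)-2-(prop-2-en-1-yl)cyclohexylidene]propanoate, via carboxylic acid 15 (not isolated)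
Conditions: Pd2(dba)3·CHCl3 (2.5 mol %), PBu3 (10 mol %), HCO2H, Et3N, THF, 40 °C; evaporate; then K2CO3, MeI, DMF, rt
Reagents that add atoms: iodomethane, CI
Why: Tsuji–Trost ionisation of the allylic lactone C–O bond by zerovalent palladium and hydride transfer from the palladium formate to the more substituted allyl terminus (formate hydrogenolysis) should give the terminal allyl arm and free the acid, whose carbonyl stays cis to C2 because the ring had fixed it, and O-alkylation of the carboxylate masks it, so that C1'' loses its oxygen and its stereocentre.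

Step 8
Reactants: 16 methyl ester
Product: 17 methyl (Z)-2-[(2S,3R,4R)-3-(3-chloro-4-methylpent-4-en-1-yl)-3,4-dimethyl-2-(prop-2-en-1-yl)cyclohexylidene]propanoate (epimers at the C–Cl carbon)
Conditions: NCS (1.1 equiv), PhSeCl (5 mol %), CH2Cl2, rt
Reagents that add atoms: N-chlorosuccinimide, O=C1CCC(=O)N1Cl
Why: Selenium-catalysed ene-type allylic chlorination, in which the electrophilic selenium species should engage only the electron-rich trisubstituted alkene (not the enoate or the monosubstituted alkene) and deliver chlorine with shift of the double bond into the isopropenyl position, the new C–Cl centre being formed without control and erased in step 10.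

Step 9
Reactants: 18 (S)-citronellal
Product: 20 (S)-3,7-dimethyloct-6-en-1-yne, via alkenyl nonaflate 19 (not isolated)
Conditions: C4F9SO2F (1.2 equiv), phosphazene base P2-Et (2.3 equiv), DMF, −10 °C to rt
Reagents that add atoms: none
Why: One-pot dehydration of an enolisable aldehyde, in which O-sulfonylation of the enolate gives the alkenyl nonaflate 19 and the phosphazene base then expels nonaflate by β-elimination to the terminal alkyne, while the purchased methyl-bearing stereocentre (later C8') carries no activated hydrogen and should be retained.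

Step 10
Reactants: 17 allylic chloride; 20 (S)-3,7-dimethyloct-6-en-1-yne
Product: 22 methyl (Z)-2-[(2S,3R,4R)-3,4-dimethyl-2-(prop-2-en-1-yl)-3-[(3E,6E,8S)-4,8,12-trimethyltrideca-3,6,11-trien-1-yl]cyclohexylidene]propanoate, via alkenylzirconocene chloride 21 (not isolated)
Conditions: 20, Cp2Zr(H)Cl, THF, rt; then 17, Pd(PPh3)4 (5 mol %), THF, 0 °C to rt
Reagents that add atoms: none
Why: Cp2Zr(H)Cl adds syn across the terminal alkyne of 20 with zirconium on the unhindered terminal carbon, which fixes the E geometry of C6'=C7' in 21 without touching the trisubstituted alkene or the adjacent C8' stereocentre. Zerovalent palladium ionises either epimer of 17 to the same 1-alkyl-2-methyl-π-allylpalladium chloride, which can relax by π–σ–π interconversion to the syn isomer; transmetalation from zirconium and reductive elimination at the unsubstituted CH2 terminus then form the C5'–C6' bond. The closest known reaction type is the palladium-catalysed (Negishi-type) coupling of alkenylzirconium or alkenylaluminium reagents with allylic halides to give 1,4-dienes. No ring is closed and no stereocentre is created: the stereorandom C–Cl centre is erased, and the syn π-allyl geometry is translated into the E trisubstituted alkene C3'=C4'. The step needs linear over branched regioselectivity, E over Z geometry and chemoselectivity; the steric contrast between the CH2 and the secondary allyl terminus, the syn preference of the alkyl substituent and the low basicity and nucleophilicity of the organozirconium (inert to the enoate ester and the terminal allyl arm, no isomerisation of the skipped diene) should secure them.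

Step 11
Reactants: 22 coupled tetraenyl ester
Product: 24 methyl (Z)-2-[(2S,3R,4R)-2-(3-hydroxypropyl)-3,4-dimethyl-3-[(3E,6E,8S)-4,8,12-trimethyltrideca-3,6,11-trien-1-yl]cyclohexylidene]propanoate, via B-alkyl-9-BBN adduct 23 (not isolated)
Conditions: 9-BBN-H (1.2 equiv), THF, 0 °C to rt; then NaOH, H2O2, 0 °C
Reagents that add atoms: hydrogen peroxide, OO
Why: Brown hydroboration–oxidation, in which the bulky 9-BBN-H should add anti-Markovnikov to the only monosubstituted alkene far faster than to the di-, tri- and tetrasubstituted alkenes and does not reduce the ester, no stereocentre being formed.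

Step 12
Reactants: 24 hydroxy ester
Product: 25 (Z)-2-[(2S,3R,4R)-2-(3-hydroxypropyl)-3,4-dimethyl-3-[(3E,6E,8S)-4,8,12-trimethyltrideca-3,6,11-trien-1-yl]cyclohexylidene]propan-1-ol (target)
Conditions: i-Bu2AlH (3.5 equiv), CH2Cl2, −78 to 0 °C; aq potassium sodium tartrate
Reagents that add atoms: none
Why: 1,2-Reduction of the conjugated ester with i-Bu2AlH should give the allylic alcohol without touching any alkene geometry or stereocentre, the free hydroxyl group merely consuming one equivalent of hydride.

Compound list
1 | propanal | CCC=O | starting material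
2 | but-3-en-2-one | CC(=O)C=C | starting material
3 | (R)-2-methyl-5-oxohexanal | CC(=O)CC[C@@H](C)C=O | intermediate
4 | (R)-4-methylcyclohex-2-en-1-one | C[C@@H]1CCC(=O)C=C1 | intermediate
5 | 5-bromo-2-methylpent-2-ene | CC(C)=CCCBr | starting material
6 | (4-methylpent-3-en-1-yl)magnesium bromide | CC(C)=CCC[Mg]Br | intermediate
7 | bromomagnesium enolate of trans-4-methyl-3-(4-methylpent-3-en-1-yl)cyclohexanone | CC(C)=CCC[C@@H]1C=C(O[Mg]Br)CC[C@H]1C | intermediate
8 | (R)-4-methyl-3-(4-methylpent-3-en-1-yl)cyclohex-2-en-1-one | CC(C)=CCCC1=CC(=O)CC[C@H]1C | intermediate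
9 | acrolein | C=CC=O | starting material
10 | lithium enolate of (3R,4R)-3,4-dimethyl-3-(4-methylpent-3-en-1-yl)cyclohexanone (C1=C2 enolate) | CC(C)=CCC[C@]1(C)[C@H](C)CCC([O-])=C1.[Li+] | intermediate
11 | (2R,3R,4R)-2-(1-hydroxyprop-2-en-1-yl)-3,4-dimethyl-3-(4-methylpent-3-en-1-yl)cyclohexan-1-one, epimers at C1'' | CC(C)=CCC[C@]1(C)[C@H](C)CCC(=O)[C@H]1C(O)C=C | intermediate
12 | 2-(diethoxyphosphoryl)propanoic acid | CCOP(=O)(OCC)C(C)C(=O)O | starting material
13 | 2-(diethoxyphosphoryl)propanoate ester of 11 | CC(C)=CCC[C@]1(C)[C@H](C)CCC(=O)[C@H]1C(C=C)OC(=O)C(C)P(=O)(OCC)OCC | intermediate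
14 | (7R,8R,8aS)-1-ethenyl-4,7,8-trimethyl-8-(4-methylpent-3-en-1-yl)-1,5,6,7,8,8a-hexahydro-3H-isochromen-3-one, epimers at C1'' | CC(C)=CCC[C@]1(C)[C@H](C)CCC2=C(C)C(=O)OC(C=C)[C@H]21 | intermediate
15 | (Z)-2-[(2S,3R,4R)-3,4-dimethyl-3-(4-methylpent-3-en-1-yl)-2-(prop-2-en-1-yl)cyclohexylidene]propanoic acid | CC(C)=CCC[C@]1(C)[C@H](C)CC/C(=C(\C)C(=O)O)[C@H]1CC=C | intermediate
16 | methyl ester of 15 | CC(C)=CCC[C@]1(C)[C@H](C)CC/C(=C(\C)C(=O)OC)[C@H]1CC=C | intermediate
17 | methyl (Z)-2-[(2S,3R,4R)-3-(3-chloro-4-methylpent-4-en-1-yl)-3,4-dimethyl-2-(prop-2-en-1-yl)cyclohexylidene]propanoate, epimers at C–Cl | C=C(C)C(Cl)CC[C@]1(C)[C@H](C)CC/C(=C(\C)C(=O)OC)[C@H]1CC=C | intermediate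
18 | (S)-citronellal | CC(C)=CCC[C@H](C)CC=O | starting material
19 | (3S)-3,7-dimethylocta-1,6-dien-1-yl nonafluorobutane-1-sulfonate, E/Z mixture | CC(C)=CCC[C@H](C)C=COS(=O)(=O)C(F)(F)C(F)(F)C(F)(F)C(F)(F)F | intermediate
20 | (S)-3,7-dimethyloct-6-en-1-yne | CC(C)=CCC[C@H](C)C#C | intermediate
21 | chlorobis(cyclopentadienyl)[(1E,3S)-3,7-dimethylocta-1,6-dien-1-yl]zirconium | CC(C)=CCC[C@H](C)/C=C/[Zr](Cl)(C1C=CC=C1)C1C=CC=C1 | intermediate
22 | methyl (Z)-2-[(2S,3R,4R)-3,4-dimethyl-2-(prop-2-en-1-yl)-3-[(3E,6E,8S)-4,8,12-trimethyltrideca-3,6,11-trien-1-yl]cyclohexylidene]propanoate | CC(C)=CCC[C@H](C)/C=C/C/C(C)=C/CC[C@]1(C)[C@H](C)CC/C(=C(\C)C(=O)OC)[C@H]1CC=C | intermediate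
23 | B-alkyl-9-borabicyclo[3.3.1]nonane adduct of 22 (boron on C3'') | CC(C)=CCC[C@H](C)/C=C/C/C(C)=C/CC[C@]1(C)[C@H](C)CC/C(=C(\C)C(=O)OC)[C@H]1CCCB2C3CCCC2CCC3 | intermediate
24 | methyl (Z)-2-[(2S,3R,4R)-2-(3-hydroxypropyl)-3,4-dimethyl-3-[(3E,6E,8S)-4,8,12-trimethyltrideca-3,6,11-trien-1-yl]cyclohexylidene]propanoate | CC(C)=CCC[C@H](C)/C=C/C/C(C)=C/CC[C@]1(C)[C@H](C)CC/C(=C(\C)C(=O)OC)[C@H]1CCCO | intermediate
25 | (Z)-2-[(2S,3R,4R)-2-(3-hydroxypropyl)-3,4-dimethyl-3-[(3E,6E,8S)-4,8,12-trimethyltrideca-3,6,11-trien-1-yl]cyclohexylidene]propan-1-ol | CC(C)=CCC[C@H](C)/C=C/C/C(C)=C/CC[C@]1(C)[C@H](C)CC/C(=C(\C)CO)[C@H]1CCCO | target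

Total step count: 12. Longest linear sequence: 11 steps (steps 1–8 and 10–12); step 9 is the side branch.

Steps most likely to fail

Step 6. Attack of the hindered α-methyl phosphonate carbanion on the ketone may be slow. Base-induced β-elimination of the acyloxy group across C2–C1'', or epimerisation at C2, could then win. The fallback sets out from 11 and comes back at 14, and it avoids any base while the ketone is still present. Acylation of 11 with 2-bromopropanoyl bromide and pyridine should give the 2-bromopropanoate F1. SmI2 in THF at −78 °C should close the ring by an intramolecular Reformatsky reaction to the β-hydroxy δ-lactone F2, in which C2 is no longer next to a carbonyl group. Dehydration with SOCl2 in pyridine, directed into conjugation by the acidic α-hydrogen of the lactone, should then give 14.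

Step 10. The secondary chloride may ionise through the rotamer that leads to the anti π-allyl complex, and coupling before syn–anti equilibration would erode the E geometry at C3'=C4'. Reductive elimination at the secondary terminus, or β-hydride loss to a 1,3-diene, may also compete. The fallback sets out from 16 and comes back at 22, and it fixes the alkene geometry before the fragments are joined. Riley oxidation (catalytic SeO2, t-BuOOH, CH2Cl2) should oxidise only the E methyl group of the homoprenyl terminus to the primary (E)-allylic alcohol F3. Methyl chloroformate and pyridine should convert it into the methyl carbonate F4. Coupling of F4 with 21 under Pd(PPh3)4 then starts directly from the syn complex of a primary E electrophile, for which retention of geometry and attack at CH2 are the normal outcome.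

Step 4. Cuprate addition to the hindered β,β-disubstituted enone may be sluggish. The enolate may also equilibrate, or the aldolate may revert, which would lower both conversion and facial selectivity at C2. The fallback sets out from 8 and comes back at 11, and it separates the two bond formations. Me2CuLi in the presence of Me3SiCl should accelerate the addition and give the isolable trimethylsilyl enol ether F5. A Mukaiyama aldol reaction of F5 with acrolein (BF3·OEt2, CH2Cl2, −78 °C) is irreversible and runs through an open transition state, with the same axial approach anti to the homoprenyl chain.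

Further compounds
F1 | step 6 | 2-bromopropanoate ester of 11 | CC(C)=CCC[C@]1(C)[C@H](C)CCC(=O)[C@H]1C(C=C)OC(=O)C(C)Br
F2 | step 6 | 4a-hydroxy-octahydroisochroman-3-one (β-hydroxy δ-lactone, saturated precursor of 14) | CC(C)=CCC[C@]1(C)[C@H](C)CCC2(O)C(C)C(=O)OC(C=C)[C@H]21
F3 | step 10 | methyl (Z)-2-[(2S,3R,4R)-3-[(E)-5-hydroxy-4-methylpent-3-en-1-yl]-3,4-dimethyl-2-(prop-2-en-1-yl)cyclohexylidene]propanoate | OC/C(C)=C/CC[C@]1(C)[C@H](C)CC/C(=C(\C)C(=O)OC)[C@H]1CC=C
F4 | step 10 | methyl carbonate of F3 | COC(=O)OC/C(C)=C/CC[C@]1(C)[C@H](C)CC/C(=C(\C)C(=O)OC)[C@H]1CC=C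
F5 | step 4 | trimethylsilyl enol ether of (3R,4R)-3,4-dimethyl-3-(4-methylpent-3-en-1-yl)cyclohexanone (C1=C2) | CC(C)=CCC[C@]1(C)[C@H](C)CCC(O[Si](C)(C)C)=C1
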